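**Retrosynthetic overview**
1. The butenolide is made last. Its C6–O(lactone) bond and its C7=C11 double bond are formed in one pot from the ten-membered α-ketol 23 (as C6 triflate), 2-(diethoxyphosphoryl)acrylic acid 27 and acetate (SN2 O-alkylation, oxa-Michael addition, intramolecular Horner–Wadsworth–Emmons); the same operation installs C13–OAc and sets C6.
2. Enabling feature: in the ten-membered carbocycle the C6 carbinol sits directly next to the C7 ring ketone (α-ketol C5–C6–C7, flanked by the C4–C5 oxirane). An electrophilic sp3 carbon and a carbonyl carbon are thus 1,2-related and match the O,C-dinucleophile (carboxylate O, phosphonate carbon C11) of the three-carbon reagent.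
3. Oxirane: hydroxyl-directed epoxidation of the (Z)-C4=C5 olefin from C6–OH (threo); inversion at C6 in the key step then gives the erythro O–C6/oxirane relation of the target.
4. Ten-membered ring: ring-closing metathesis (C4=C5) of diene-dione 15; C6/C7 come from a (Z)-γ-alkoxyallylboration of aldehyde 9; C8/C10 come from (S)-γ-(trityloxymethyl)-γ-butyrolactone 1 (trans-methylation, Weinreb opening, Grignard addition).
5. Order of ring formation: carbocycle (step 10), oxirane (step 16), butenolide (step 19); the C8 ester is attached before the key step and unmasked last.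

Key step: step 19

Remark: locants in the Why lines follow germacrane numbering (C1 ring ketone, C4/C5 oxirane, C6 lactone O–CH, C7/C11 butenolide olefin, C8 ester O–CH, C10 CHMe, C12 lactone C=O, C13 CH2OAc); the allylborane from (+)-Ipc2BOMe is assumed to attack the aldehyde face opposite to that attacked by the (−)-series reagent.

**Step 1**
Reactants: 1 (S)-5-[(trityloxy)methyl]dihydrofuran-2(3H)-one
Product: 2 (3R,5S)-3-methyl-5-[(trityloxy)methyl]dihydrofuran-2(3H)-one
Conditions: LiN(i-Pr)2, THF, −78 °C; MeI, −78 °C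
Reagents that add atoms: iodomethane CI
Why: Enolate alkylation of a γ-substituted butyrolactone; the lithium enolate is methylated anti to the bulky trityloxymethyl group at C8, which should give the trans lactone and so sets C10 (R) from C8.

**Step 2**
Reactants: 2 (3R,5S)-3-methyl-5-[(trityloxy)methyl]dihydrofuran-2(3H)-one
Product: 3 (2R,4S)-4-hydroxy-N-methoxy-N,2-dimethyl-5-(trityloxy)pentanamide
Conditions: MeNH(OMe)·HCl, i-PrMgCl, THF, −20 → 0 °C
Reagents that add atoms: N,O-dimethylhydroxylamine hydrochloride CNOC.Cl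
Why: Aminolysis of the lactone by the chloromagnesium amide (Weinreb amide formation) is non-acidic, so the trityl ether and the C10 centre should survive.

**Step 3**
Reactants: 3 (2R,4S)-4-hydroxy-N-methoxy-N,2-dimethyl-5-(trityloxy)pentanamide
Product: 4 (2R,4S)-4-[(tert-butyldimethylsilyl)oxy]-N-methoxy-N,2-dimethyl-5-(trityloxy)pentanamide
Conditions: TBSCl, imidazole, DMAP (cat.), DMF, 0 °C → rt
Reagents that add atoms: tert-butyldimethylsilyl chloride CC(C)(C)[Si](C)(C)Cl
Why: Standard silylation of the secondary C8 alcohol, which also blocks relactonisation.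

**Step 4**
Reactants: 4 (2R,4S)-4-[(tert-butyldimethylsilyl)oxy]-N-methoxy-N,2-dimethyl-5-(trityloxy)pentanamide and 5 4-bromo-2-methylbut-1-ene
Product: 7 (6R,8S)-8-[(tert-butyldimethylsilyl)oxy]-2,6-dimethyl-9-(trityloxy)non-1-en-5-one, via Grignard reagent 6 (not isolated)
Conditions: 5, Mg, THF, rt; then 4, THF, 0 °C; aq NH4Cl
Reagents that add atoms: none
Why: Weinreb ketone synthesis; the stable magnesium chelate stops after one addition and gives the C1 ketone with the C2–C4 isopropenyl tail without touching C10.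

**Step 5**
Reactants: 7 (6R,8S)-8-[(tert-butyldimethylsilyl)oxy]-2,6-dimethyl-9-(trityloxy)non-1-en-5-one
Product: 8 (6R,8S)-8-[(tert-butyldimethylsilyl)oxy]-9-hydroxy-2,6-dimethylnon-1-en-5-one
Conditions: Et2AlCl, CH2Cl2, −78 → −20 °C; aq NaHCO3
Reagents that add atoms: none
Why: Lewis acid cleavage of the trityl ether, which should leave the secondary TBS ether intact and avoids the acid/methanol conditions that would ketalise the δ-hydroxy ketone.

**Step 6**
Reactants: 8 (6R,8S)-8-[(tert-butyldimethylsilyl)oxy]-9-hydroxy-2,6-dimethylnon-1-en-5-one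
Product: 9 (2S,4R)-2-[(tert-butyldimethylsilyl)oxy]-4,8-dimethyl-5-oxonon-8-enal
Conditions: Dess–Martin periodinane, NaHCO3, CH2Cl2, 0 °C → rt; used crude
Reagents that add atoms: none
Why: Buffered Dess–Martin oxidation should give the α-silyloxy aldehyde without epimerising C8.

**Step 7**
Reactants: 10 4-methoxybenzyl alcohol and 11 allyl bromide
Product: 12 1-[(allyloxy)methyl]-4-methoxybenzene
Conditions: NaH, THF/DMF, 0 °C; then 11, Bu4NI (cat.), rt
Reagents that add atoms: none
Why: Williamson ether synthesis.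

**Step 8**
Reactants: 9 (2S,4R)-2-[(tert-butyldimethylsilyl)oxy]-4,8-dimethyl-5-oxonon-8-enal and 12 1-[(allyloxy)methyl]-4-methoxybenzene
Product: 14 (6R,8S,9R,10S)-8-[(tert-butyldimethylsilyl)oxy]-9-hydroxy-10-[(4-methoxybenzyl)oxy]-2,6-dimethyldodeca-1,11-dien-5-one, via allylborane 13 (not isolated)
Conditions: 12, s-BuLi, THF, −78 °C; (+)-Ipc2BOMe; BF3·OEt2; then 9, −78 °C; NaBO3·4H2O, THF/H2O, rt
Reagents that add atoms: none
Why: Brown (Z)-γ-alkoxyallylboration; the closed chair transition state gives the syn C6-OPMB/C7-OH pair, and the reagent should attack the Re face of the aldehyde (reagent control, matched with Felkin–Anh control by the C8 silyloxy group), which sets C6 as S, while the C1 ketone is not attacked at −78 °C.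

**Step 9**
Reactants: 14 (6R,8S,9R,10S)-8-[(tert-butyldimethylsilyl)oxy]-9-hydroxy-10-[(4-methoxybenzyl)oxy]-2,6-dimethyldodeca-1,11-dien-5-one
Product: 15 (3S,5S,7R)-5-[(tert-butyldimethylsilyl)oxy]-3-[(4-methoxybenzyl)oxy]-7,11-dimethyldodeca-1,11-diene-4,8-dione
Conditions: Dess–Martin periodinane, NaHCO3, CH2Cl2, 0 °C → rt
Reagents that add atoms: none
Why: Neutral Dess–Martin oxidation of the C7 carbinol, which should not isomerise the β,γ-unsaturated α-alkoxy ketone.

**Step 10**
Reactants: 15 (3S,5S,7R)-5-[(tert-butyldimethylsilyl)oxy]-3-[(4-methoxybenzyl)oxy]-7,11-dimethyldodeca-1,11-diene-4,8-dione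
Product: 16 (2R,4S,6S,7Z)-4-[(tert-butyldimethylsilyl)oxy]-6-[(4-methoxybenzyl)oxy]-2,8-dimethylcyclodec-7-ene-1,5-dione
Conditions: second-generation Grubbs catalyst (H2IMes)(PCy3)Cl2Ru=CHPh (15 mol %), 1,4-benzoquinone (30 mol %), toluene (1 mM), 80 °C
Reagents that add atoms: none
Why: Ring-closing metathesis of a monosubstituted with a 1,1-disubstituted olefin at high dilution; in a ten-membered ring only the (Z)-trisubstituted olefin (C3 and C6 cis) is low in strain, and benzoquinone suppresses hydride-mediated isomerisation of the vinyl ketone.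

**Step 11**
Reactants: 16 (2R,4S,6S,7Z)-4-[(tert-butyldimethylsilyl)oxy]-6-[(4-methoxybenzyl)oxy]-2,8-dimethylcyclodec-7-ene-1,5-dione
Product: 17 (2R,4S,6S,7Z)-4-hydroxy-6-[(4-methoxybenzyl)oxy]-2,8-dimethylcyclodec-7-ene-1,5-dione
Conditions: 48% aq HF, MeCN, 0 °C → rt
Reagents that add atoms: none
Why: Cleavage of the C8 silyl ether by HF under mildly acidic conditions that leave the PMB ether, the olefin and the ketones untouched.

**Step 12**
Reactants: 18 ethyl 2-(hydroxymethyl)acrylate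
Product: 19 ethyl 2-{[(tert-butyldimethylsilyl)oxy]methyl}acrylate
Conditions: TBSCl, imidazole, CH2Cl2, rt
Reagents that add atoms: tert-butyldimethylsilyl chloride CC(C)(C)[Si](C)(C)Cl
Why: Standard silylation of the primary allylic alcohol.

**Step 13**
Reactants: 19 ethyl 2-{[(tert-butyldimethylsilyl)oxy]methyl}acrylate
Product: 20 2-{[(tert-butyldimethylsilyl)oxy]methyl}acrylic acid
Conditions: LiOH·H2O, THF/H2O, 0 °C; 1 M HCl to pH 4
Reagents that add atoms: lithium hydroxide monohydrate [Li+].[OH-].O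
Why: Saponification at 0 °C, where hydroxide should attack the ester faster than it adds to the 2-substituted acrylate.

**Step 14**
Reactants: 17 (2R,4S,6S,7Z)-4-hydroxy-6-[(4-methoxybenzyl)oxy]-2,8-dimethylcyclodec-7-ene-1,5-dione and 20 2-{[(tert-butyldimethylsilyl)oxy]methyl}acrylic acid
Product: 21 (1S,3S,4Z,9R)-3-[(4-methoxybenzyl)oxy]-5,9-dimethyl-2,8-dioxocyclodec-4-en-1-yl 2-{[(tert-butyldimethylsilyl)oxy]methyl}acrylate
Conditions: EDC·HCl, DMAP (0.2 equiv), CH2Cl2, 0 °C → rt
Reagents that add atoms: none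
Why: Steglich esterification of the secondary C8 alcohol, done now so that no acylation is needed once the sensitive butenolide–oxirane array is in place.

**Step 15**
Reactants: 21 (1S,3S,4Z,9R)-3-[(4-methoxybenzyl)oxy]-5,9-dimethyl-2,8-dioxocyclodec-4-en-1-yl 2-{[(tert-butyldimethylsilyl)oxy]methyl}acrylate
Product: 22 (1S,3S,4Z,9R)-3-hydroxy-5,9-dimethyl-2,8-dioxocyclodec-4-en-1-yl 2-{[(tert-butyldimethylsilyl)oxy]methyl}acrylate
Conditions: DDQ, CH2Cl2/pH 7 buffer (10:1), 0 °C
Reagents that add atoms: none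
Why: Oxidative PMB cleavage by DDQ at pH 7 frees the C6 allylic alcohol without touching silyl ether, olefins or ketones.

**Step 16**
Reactants: 22 (1S,3S,4Z,9R)-3-hydroxy-5,9-dimethyl-2,8-dioxocyclodec-4-en-1-yl 2-{[(tert-butyldimethylsilyl)oxy]methyl}acrylate
Product: 23 (1S,2S,4S,6R,10R)-2-hydroxy-6,10-dimethyl-3,7-dioxo-11-oxabicyclo[8.1.0]undecan-4-yl 2-{[(tert-butyldimethylsilyl)oxy]methyl}acrylate
Conditions: m-CPBA, NaHCO3, CH2Cl2, −20 → 0 °C
Reagents that add atoms: 3-chloroperoxybenzoic acid OOC(=O)c1cccc(Cl)c1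
Why: Hydroxyl-directed (Henbest) epoxidation; A(1,3) strain with C3 keeps C6–H in the olefin plane, so the C6 hydroxyl should deliver the peracid to its own, outer face and give the threo (trans) epoxy alcohol with 4R,5S configuration, as for acyclic (Z)-allylic alcohols and medium-ring (Z)-cycloalk-2-enols; the acrylate is too electron-poor to react.

**Step 17**
Reactants: 24 tert-butyl 2-(diethoxyphosphoryl)acetate
Product: 26 tert-butyl 2-(diethoxyphosphoryl)acrylate, via hydroxymethyl adduct 25 (not isolated)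
Conditions: (CH2O)n, piperidine (cat.), MeOH, reflux; then TsOH·H2O (cat.), toluene, 80 °C, azeotropic removal of water
Reagents that add atoms: formaldehyde (as paraformaldehyde) C=O
Why: Knoevenagel-type hydroxymethylation of the phosphonoacetate followed by acid-catalysed dehydration, the usual route to 2-phosphonoacrylates.

**Step 18**
Reactants: 26 tert-butyl 2-(diethoxyphosphoryl)acrylate
Product: 27 2-(diethoxyphosphoryl)acrylic acid
Conditions: CF3CO2H/CH2Cl2 (1:2), 0 °C → rt; evaporation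
Reagents that add atoms: none
Why: Acidolysis of the tert-butyl ester (loss of isobutene) frees the acid without a nucleophile that could add to the acrylate.

**Step 19**
Reactants: 23 (1S,2S,4S,6R,10R)-2-hydroxy-6,10-dimethyl-3,7-dioxo-11-oxabicyclo[8.1.0]undecan-4-yl 2-{[(tert-butyldimethylsilyl)oxy]methyl}acrylate and 27 2-(diethoxyphosphoryl)acrylic acid
Product: 30 (4R,5S,6S,8S,10R)-13-acetoxy-8-[(2-{[(tert-butyldimethylsilyl)oxy]methyl}acryloyl)oxy]-4,5-epoxy-1-oxogermacr-7(11)-en-12,6-olide, via triflate 28 (not isolated), via phosphonoacrylate ester 29 (not isolated)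
Conditions: Tf2O, 2,6-lutidine, CH2Cl2, −78 °C; then 27 (1.1 equiv), Cs2CO3 (0.55 equiv), 18-crown-6, MeCN, −40 → 0 °C; then Bu4NOAc (4 equiv), AcOH (1 equiv), 0 °C → rt
Reagents that add atoms: tetrabutylammonium acetate CCCC[N+](CCCC)(CCCC)CCCC.CC(=O)[O-]
Why: Proposed new method: the α-ketol is triflated at C6 and the cesium carboxylate of 27 displaces the triflate by SN2 (O–C6 bond, inversion, as known for α-keto triflates); acetate then adds reversibly to the doubly activated 2-phosphonoacrylate of 29 (oxa-Michael) to give the phosphonate carbanion carrying CH2OAc at C11, which attacks the neighbouring C7 ketone and loses diethyl phosphate (intramolecular Horner–Wadsworth–Emmons) to form C7=C11. The closest known reactions are the alkylation/intramolecular Horner–Wadsworth–Emmons butenolide synthesis from α-halo ketones and phosphonoacetic acid salts and the tandem Michael/Horner–Wadsworth–Emmons reactions of 2-phosphonoacrylates with thiolate, alkoxide and amine donors; new is acetate as the Michael donor, which is reasonable because retro-Michael loss of acetate only regenerates 29 while the olefination is irreversible. The butenolide closes by 5-exo-trig addition of C11 to C7 followed by syn elimination from the oxaphosphetane. The only new stereocentre, C6, is fixed by the stereospecific SN2 inversion of the threo triflate 28, which gives the erythro (6S) arrangement of the target. The step needs O-alkylation at C6 by the phosphonoacrylate before any acetate is present (order of addition), olefination of the C7 and not the C1 ketone (a five-membered ring forms only from C7), and survival of the oxirane and of C8/C10, for which the acetate/acetic acid buffer is too weakly basic to enolise the α-acyloxy ketone.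

**Step 20**
Reactants: 30 (4R,5S,6S,8S,10R)-13-acetoxy-8-[(2-{[(tert-butyldimethylsilyl)oxy]methyl}acryloyl)oxy]-4,5-epoxy-1-oxogermacr-7(11)-en-12,6-olide
Product: 31 (4R,5S,6S,8S,10R)-13-acetoxy-4,5-epoxy-8-{[2-(hydroxymethyl)acryloyl]oxy}-1-oxogermacr-7(11)-en-12,6-olide (target, CNP0258719.1)
Conditions: HF·pyridine, pyridine, THF, 0 °C → rt
Reagents that add atoms: none
Why: Buffered HF·pyridine removes the primary TBS ether; no base is present that could deprotonate C6–H of the butenolide and no strong acid that could open the trisubstituted oxirane.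

**Compound list**
1 | (S)-5-[(trityloxy)methyl]dihydrofuran-2(3H)-one | O=C1CC[C@@H](COC(c2ccccc2)(c2ccccc2)c2ccccc2)O1 | starting material
2 | (3R,5S)-3-methyl-5-[(trityloxy)methyl]dihydrofuran-2(3H)-one | C[C@@H]1C[C@@H](COC(c2ccccc2)(c2ccccc2)c2ccccc2)OC1=O | intermediate
3 | (2R,4S)-4-hydroxy-N-methoxy-N,2-dimethyl-5-(trityloxy)pentanamide | C(c1ccccc1)(c1ccccc1)(c1ccccc1)OC[C@@H](O)C[C@@H](C)C(=O)N(C)OC | intermediate
4 | (2R,4S)-4-[(tert-butyldimethylsilyl)oxy]-N-methoxy-N,2-dimethyl-5-(trityloxy)pentanamide | C(c1ccccc1)(c1ccccc1)(c1ccccc1)OC[C@@H](O[Si](C)(C)C(C)(C)C)C[C@@H](C)C(=O)N(C)OC | intermediate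
5 | 4-bromo-2-methylbut-1-ene | C=C(C)CCBr | starting material
6 | (3-methylbut-3-en-1-yl)magnesium bromide | C=C(C)CC[Mg]Br | intermediate
7 | (6R,8S)-8-[(tert-butyldimethylsilyl)oxy]-2,6-dimethyl-9-(trityloxy)non-1-en-5-one | C(c1ccccc1)(c1ccccc1)(c1ccccc1)OC[C@@H](O[Si](C)(C)C(C)(C)C)C[C@@H](C)C(=O)CCC(C)=C | intermediate
8 | (6R,8S)-8-[(tert-butyldimethylsilyl)oxy]-9-hydroxy-2,6-dimethylnon-1-en-5-one | OC[C@@H](O[Si](C)(C)C(C)(C)C)C[C@@H](C)C(=O)CCC(C)=C | intermediate
9 | (2S,4R)-2-[(tert-butyldimethylsilyl)oxy]-4,8-dimethyl-5-oxonon-8-enal | O=C[C@@H](O[Si](C)(C)C(C)(C)C)C[C@@H](C)C(=O)CCC(C)=C | intermediate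
10 | 4-methoxybenzyl alcohol | COc1ccc(CO)cc1 | starting material
11 | allyl bromide | C=CCBr | starting material
12 | 1-[(allyloxy)methyl]-4-methoxybenzene | C=CCOCc1ccc(OC)cc1 | intermediate
13 | [(Z)-3-[(4-methoxybenzyl)oxy]prop-2-en-1-yl]bis[(1S,2R,3S,5S)-2,6,6-trimethylbicyclo[3.1.1]heptan-3-yl]borane | COc1ccc(CO/C=C\CB([C@H]2C[C@H]3C[C@@H]([C@@H]2C)C3(C)C)[C@H]2C[C@H]3C[C@@H]([C@@H]2C)C3(C)C)cc1 | intermediate
14 | (6R,8S,9R,10S)-8-[(tert-butyldimethylsilyl)oxy]-9-hydroxy-10-[(4-methoxybenzyl)oxy]-2,6-dimethyldodeca-1,11-dien-5-one | C=C[C@H](OCc1ccc(OC)cc1)[C@@H](O)[C@@H](O[Si](C)(C)C(C)(C)C)C[C@@H](C)C(=O)CCC(C)=C | intermediate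
15 | (3S,5S,7R)-5-[(tert-butyldimethylsilyl)oxy]-3-[(4-methoxybenzyl)oxy]-7,11-dimethyldodeca-1,11-diene-4,8-dione | C=C[C@H](OCc1ccc(OC)cc1)C(=O)[C@@H](O[Si](C)(C)C(C)(C)C)C[C@@H](C)C(=O)CCC(C)=C | intermediate
16 | (2R,4S,6S,7Z)-4-[(tert-butyldimethylsilyl)oxy]-6-[(4-methoxybenzyl)oxy]-2,8-dimethylcyclodec-7-ene-1,5-dione | CC(C)(C)[Si](C)(C)O[C@H]1C[C@@H](C)C(=O)CC/C(C)=C\[C@H](OCc2ccc(OC)cc2)C1=O | intermediate
17 | (2R,4S,6S,7Z)-4-hydroxy-6-[(4-methoxybenzyl)oxy]-2,8-dimethylcyclodec-7-ene-1,5-dione | O[C@H]1C[C@@H](C)C(=O)CC/C(C)=C\[C@H](OCc2ccc(OC)cc2)C1=O | intermediate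
18 | ethyl 2-(hydroxymethyl)acrylate | C=C(CO)C(=O)OCC | starting material
19 | ethyl 2-{[(tert-butyldimethylsilyl)oxy]methyl}acrylate | C=C(CO[Si](C)(C)C(C)(C)C)C(=O)OCC | intermediate
20 | 2-{[(tert-butyldimethylsilyl)oxy]methyl}acrylic acid | C=C(CO[Si](C)(C)C(C)(C)C)C(=O)O | intermediate
21 | (1S,3S,4Z,9R)-3-[(4-methoxybenzyl)oxy]-5,9-dimethyl-2,8-dioxocyclodec-4-en-1-yl 2-{[(tert-butyldimethylsilyl)oxy]methyl}acrylate | C=C(CO[Si](C)(C)C(C)(C)C)C(=O)O[C@H]1C[C@@H](C)C(=O)CC/C(C)=C\[C@H](OCc2ccc(OC)cc2)C1=O | intermediate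
22 | (1S,3S,4Z,9R)-3-hydroxy-5,9-dimethyl-2,8-dioxocyclodec-4-en-1-yl 2-{[(tert-butyldimethylsilyl)oxy]methyl}acrylate | C=C(CO[Si](C)(C)C(C)(C)C)C(=O)O[C@H]1C[C@@H](C)C(=O)CC/C(C)=C\[C@H](O)C1=O | intermediate
23 | (1S,2S,4S,6R,10R)-2-hydroxy-6,10-dimethyl-3,7-dioxo-11-oxabicyclo[8.1.0]undecan-4-yl 2-{[(tert-butyldimethylsilyl)oxy]methyl}acrylate | C=C(CO[Si](C)(C)C(C)(C)C)C(=O)O[C@H]1C[C@@H](C)C(=O)CC[C@@]2(C)O[C@H]2[C@H](O)C1=O | intermediate
24 | tert-butyl 2-(diethoxyphosphoryl)acetate | CCOP(=O)(CC(=O)OC(C)(C)C)OCC | starting material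
25 | tert-butyl 2-(diethoxyphosphoryl)-3-hydroxypropanoate (racemic) | CCOP(=O)(OCC)C(CO)C(=O)OC(C)(C)C | intermediate
26 | tert-butyl 2-(diethoxyphosphoryl)acrylate | C=C(C(=O)OC(C)(C)C)P(=O)(OCC)OCC | intermediate
27 | 2-(diethoxyphosphoryl)acrylic acid | C=C(C(=O)O)P(=O)(OCC)OCC | intermediate
28 | (1S,2S,4S,6R,10R)-6,10-dimethyl-3,7-dioxo-2-{[(trifluoromethyl)sulfonyl]oxy}-11-oxabicyclo[8.1.0]undecan-4-yl 2-{[(tert-butyldimethylsilyl)oxy]methyl}acrylate | C=C(CO[Si](C)(C)C(C)(C)C)C(=O)O[C@H]1C[C@@H](C)C(=O)CC[C@@]2(C)O[C@H]2[C@H](OS(=O)(=O)C(F)(F)F)C1=O | intermediate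
29 | (1S,2R,4S,6R,10R)-4-[(2-{[(tert-butyldimethylsilyl)oxy]methyl}acryloyl)oxy]-6,10-dimethyl-3,7-dioxo-11-oxabicyclo[8.1.0]undecan-2-yl 2-(diethoxyphosphoryl)acrylate | C=C(CO[Si](C)(C)C(C)(C)C)C(=O)O[C@H]1C[C@@H](C)C(=O)CC[C@@]2(C)O[C@H]2[C@@H](OC(=O)C(=C)P(=O)(OCC)OCC)C1=O | intermediate
30 | (4R,5S,6S,8S,10R)-13-acetoxy-8-[(2-{[(tert-butyldimethylsilyl)oxy]methyl}acryloyl)oxy]-4,5-epoxy-1-oxogermacr-7(11)-en-12,6-olide | C=C(CO[Si](C)(C)C(C)(C)C)C(=O)O[C@H]1C[C@@H](C)C(=O)CC[C@@]2(C)O[C@H]2[C@H]2OC(=O)C(COC(C)=O)=C12 | intermediate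
31 | (4R,5S,6S,8S,10R)-13-acetoxy-4,5-epoxy-8-{[2-(hydroxymethyl)acryloyl]oxy}-1-oxogermacr-7(11)-en-12,6-olide | C=C(CO)C(=O)O[C@H]1C[C@@H](C)C(=O)CC[C@@]2(C)O[C@H]2[C@H]2OC(=O)C(COC(C)=O)=C12 | target

**Step count and risks**
Total step count: 20. Longest linear sequence: 15 steps (steps 1–6, 8–11, 14–16, 19, 20, from compound 1).

Steps most likely to fail:

1. Step 19 (proposed new method). The acetate may add too slowly to the phosphonoacrylate, or the buffered medium may open the oxirane by β-elimination from C6 before the olefination is complete. The fallback uses known chemistry, sets out from 23 and comes back at 30. Compound 23 is triflated and alkylated with the cesium salt of 27 as before, but ester 29 is isolated. Treatment of 29 with 4-methoxybenzyl alcohol 10 and t-BuOK (1 equiv) in THF at −78 °C (alkoxide oxa-Michael addition followed by intramolecular Horner–Wadsworth–Emmons olefination, a known tandem for 2-phosphonoacrylates) should give (4R,5S,6S,8S,10R)-8-[(2-{[(tert-butyldimethylsilyl)oxy]methyl}acryloyl)oxy]-4,5-epoxy-13-[(4-methoxybenzyl)oxy]-1-oxogermacr-7(11)-en-12,6-olide F1. DDQ at pH 7 should then give the 13-hydroxy butenolide (4R,5S,6S,8S,10R)-8-[(2-{[(tert-butyldimethylsilyl)oxy]methyl}acryloyl)oxy]-4,5-epoxy-13-hydroxy-1-oxogermacr-7(11)-en-12,6-olide F2, and Ac2O/pyridine returns 30.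

2. Step 10. Cross-metathesis oligomerisation through the vinyl group and isomerisation of the β,γ-unsaturated ketone may outrun closure of the strained ring. The fallback uses a temporary ring as template, sets out from 14 and comes back at 16. With MeOH, HC(OMe)3 and PPTS, 14 should close to the six-membered cyclic methyl ketal (3R,5S,6R)-5-[(tert-butyldimethylsilyl)oxy]-2-methoxy-6-{(1S)-1-[(4-methoxybenzyl)oxy]prop-2-en-1-yl}-3-methyl-2-(3-methylbut-3-en-1-yl)tetrahydro-2H-pyran (anomeric mixture) F3, in which oxygen bridges C7 and C1. Ring-closing metathesis then has to close only an eight-membered ring, giving the bridged ketal (1R,2S,3Z,7S,8R,10S)-10-[(tert-butyldimethylsilyl)oxy]-7-methoxy-2-[(4-methoxybenzyl)oxy]-4,8-dimethyl-11-oxabicyclo[5.3.1]undec-3-ene F4. Mild aqueous acid (AcOH/THF/H2O) should open it to (4Z,6S,7R,8S,10R)-8-[(tert-butyldimethylsilyl)oxy]-7-hydroxy-6-[(4-methoxybenzyl)oxy]-4,10-dimethylcyclodec-4-en-1-one F5, and Dess–Martin oxidation of the C7 carbinol gives 16.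

3. Step 16. Facial selectivity may be poor or reversed if the macrocycle presents the other olefin face to the peracid, which would give the erythro epoxy alcohol. The fallback delivers oxygen to the opposite face through a bromohydrin, sets out from 22 and comes back at 23. NBS in wet DME should form the bromonium ion on the face the peracid prefers and add water at C4 from the other face, giving (1S,3R,4R,5R,9R)-4-bromo-3,5-dihydroxy-5,9-dimethyl-2,8-dioxocyclodecyl 2-{[(tert-butyldimethylsilyl)oxy]methyl}acrylate F6. Ag2O then closes the oxirane by displacement of bromide at C5 by the C4 hydroxyl, giving 23.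

**Further compounds**
F1 | step 19 | (4R,5S,6S,8S,10R)-8-[(2-{[(tert-butyldimethylsilyl)oxy]methyl}acryloyl)oxy]-4,5-epoxy-13-[(4-methoxybenzyl)oxy]-1-oxogermacr-7(11)-en-12,6-olide | C=C(CO[Si](C)(C)C(C)(C)C)C(=O)O[C@H]1C[C@@H](C)C(=O)CC[C@@]2(C)O[C@H]2[C@H]2OC(=O)C(COCc3ccc(OC)cc3)=C12
F2 | step 19 | (4R,5S,6S,8S,10R)-8-[(2-{[(tert-butyldimethylsilyl)oxy]methyl}acryloyl)oxy]-4,5-epoxy-13-hydroxy-1-oxogermacr-7(11)-en-12,6-olide | C=C(CO[Si](C)(C)C(C)(C)C)C(=O)O[C@H]1C[C@@H](C)C(=O)CC[C@@]2(C)O[C@H]2[C@H]2OC(=O)C(CO)=C12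
F3 | step 10 | (3R,5S,6R)-5-[(tert-butyldimethylsilyl)oxy]-2-methoxy-6-{(1S)-1-[(4-methoxybenzyl)oxy]prop-2-en-1-yl}-3-methyl-2-(3-methylbut-3-en-1-yl)tetrahydro-2H-pyran (anomeric mixture) | COC1(CCC(C)=C)[C@H](C)C[C@H](O[Si](C)(C)C(C)(C)C)[C@H](O1)[C@@H](OCc1ccc(OC)cc1)C=C
F4 | step 10 | (1R,2S,3Z,7S,8R,10S)-10-[(tert-butyldimethylsilyl)oxy]-7-methoxy-2-[(4-methoxybenzyl)oxy]-4,8-dimethyl-11-oxabicyclo[5.3.1]undec-3-ene | CO[C@]1(CC/C(C)=C\[C@H](OCc3ccc(OC)cc3)[C@H]2O1)[C@H](C)C[C@@H]2O[Si](C)(C)C(C)(C)C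
F5 | step 10 | (4Z,6S,7R,8S,10R)-8-[(tert-butyldimethylsilyl)oxy]-7-hydroxy-6-[(4-methoxybenzyl)oxy]-4,10-dimethylcyclodec-4-en-1-one | CC(C)(C)[Si](C)(C)O[C@H]1C[C@@H](C)C(=O)CC/C(C)=C\[C@H](OCc2ccc(OC)cc2)[C@H]1O
F6 | step 16 | (1S,3R,4R,5R,9R)-4-bromo-3,5-dihydroxy-5,9-dimethyl-2,8-dioxocyclodecyl 2-{[(tert-butyldimethylsilyl)oxy]methyl}acrylate | C=C(CO[Si](C)(C)C(C)(C)C)C(=O)O[C@H]1C[C@@H](C)C(=O)CC[C@@](C)(O)[C@H](Br)[C@H](O)C1=O
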